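Compound numbers used throughout: 1–14 as defined in the steps and the compound list; 2 and 11 are the precursors of the key step, 12 is its product, and 14 is piscisoflavone A.

## The problem

Piscisoflavone A (14) is an isoflavone: ring B is bonded through C1' to C3 of a chromen-4-one, the pyranone ring C is fused to ring A at C4a–C8a, and C2 carries only hydrogen. There is no stereocentre, so nothing has to be controlled in space; the difficulty is entirely regiochemical. Ring B is pentasubstituted (C1' aryl link, 2'-OH, 3'-prenyl, 4'-OH, 5'-OMe). The prenyl group sits between two phenols that must stay distinct from the 5'-methyl ether, so the substituents have to be placed one at a time and a late demethylation is not available. The prenyl alkene excludes hydrogenolysis, electrophilic halogen sources and strong Lewis acids late in the route, and under protic acid it can close onto either flanking phenol to give a 2,2-dimethylchroman. The 1,2,4-trioxygenated ring B is easily oxidised once its phenols are free, and C2 of the chromone is open to hydroxide or alkoxide, which cleave ring C. The feature that makes the key step possible is that the C4 carbonyl and O1 sit on the adjacent ring A carbons C4a and C8a, which is the pattern of a salicylaldehyde. C2–C3 is then a two-carbon unit with ring B on C3, that is, the two carbons of a ring B arylalkyne, whose other terminus can carry a silyl group that occupies C2 during ring construction and is later exchanged for hydrogen.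

## Retrosynthesis

**14 from 13.** The three O–CH2OMe bonds at O7, O2' and O4' are cut last. A single acetal type for all three phenols means one mild solvolysis ends the route. Benzyl ethers would need a hydrogenolysis that reduces the prenyl alkene, and methyl ethers could not be removed beside the 5'-OMe. 13 is not simpler in skeleton, but its ring B is no longer oxidation-prone, and the same acetals serve earlier as directing groups for metalation. The forward reaction has to cleave three aryl MOM ethers without protonating the prenyl alkene between O2' and O4'.

**13 from 12.** The C2–H bond is traced back to a C2–SiMe3 bond. A hydrogen at C2 would require a terminal alkyne in the annulation, which would dimerise under copper-mediated oxidative conditions and give no control of orientation. The trimethylsilyl group is the smallest substituent that can steer the alkyne and then leave. The forward step is a protodesilylation that must not open the pyranone.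

**12 from 2 and 11.** Ring C is opened at C3–C4 and O1–C2. This gives the salicylaldehyde 2 (ring A with C4 and O1) and the aryl(silyl)alkyne 11 (ring B with C3 and C2).
- The neighbouring cuts are C3–C1' (cross-coupling of a preformed 3-halochromone) and the deoxybenzoin cut with a separate one-carbon unit for C2. Both build ring C in steps apart from the fragment union.
- The chosen cut joins the halves and closes ring C in one operation, and the aldehyde carbon arrives directly at the ketone oxidation level.
- Both precursors are plain benzene derivatives without a heterocycle.
- The forward reaction must bond the aryl-bearing alkyne carbon to the acyl carbon and the silyl-bearing carbon to oxygen, and must tolerate the prenyl alkene and three MOM ethers.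

**11 from 9 and 10.** The C1'–C(sp) bond is cut to the aryl iodide 9 and the silylalkyne 10. A Sonogashira coupling delivers the alkyne already silylated, whereas homologation of an aldehyde would need extra steps and a separate silylation. The forward reaction has to work on an electron-rich, ortho-substituted iodide, which is why iodine rather than bromine is chosen.

**9 from 7 through 8.** The C1'–I bond is cut to the aryllithium 8, formed from 7 by OMOM-directed ortho-metalation. Electrophilic iodination would reach the same carbon but would also attack the prenyl alkene, so the anionic route is preferred. The forward step must lithiate the ring position next to the OMOM group rather than the one next to OMe or the benzylic CH2.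

**7 from 4 and 5 through 6.** The C3'–CH2 bond is cut to the aryllithium 6 and prenyl bromide 5. Friedel–Crafts prenylation of a resorcinol gives isomer mixtures, and a Claisen route delivers the reversed allyl unit unless lengthened. The C–H bond between two OMOM groups is instead lithiated regiospecifically. The forward step needs alkylation at the primary carbon of the allylic bromide.

**4 from 3, and 2 from 1.** Both are O–CH2OMe disconnections to the purchasable phenols 3 and 1. In 1 the 2-OH is hydrogen-bonded to the aldehyde, so the 4-OH alone is masked and the 2-OH stays free as the directing group for the key step.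

## Roads not taken

**Alternative 1:** The cut is at C4a–C4 and C4–C3. 2-Iodo-5-(methoxymethoxy)phenyl acetate A1, the benzylzinc chloride A2 (ArCH2ZnCl, Ar = 5-methoxy-2,4-bis(methoxymethoxy)-3-prenylphenyl) and CO would be joined by Pd(PPh3)4 in a carbonylative Negishi-type coupling to the deoxybenzoin A3. Acetate removal and condensation with a one-carbon electrophile would then supply C2 and close ring C.
- Merits: the endgame from a deoxybenzoin to an isoflavone is the most travelled one, and the position of ring B at C3 is fixed by constitution. On regiochemical certainty this road is better than the chosen one.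
- Weak points: A2 needs a benzylic carbon installed at C1' and converted into a halide that, with three alkoxy donors on the ring, ionises and homocouples readily during zinc insertion. Direct, non-carbonylative coupling competes with CO insertion. C2 is still missing after the key step.
- Comparison: the sequence would be about four steps longer. The chosen plan sets against its own regiochemical question a shorter, convergent route in which ring C is formed with C2 in place, without a labile benzylic organometallic or pressurised gas.

**Alternative 2:** Ring B itself is cut at C5'–C6', C1'–C2' and C2'–C3'. 3-Ethynyl-7-(methoxymethoxy)chromen-4-one A4 and the carbene complex (CO)5Cr=C(OMe)C(OCH2OMe)=CH2 A5 would combine with one CO ligand in a Dötz benzannulation to the 2'-hydroxyisoflavone A6.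
- Merits: the link of ring B to C3 is unambiguous, benzannulation of terminal alkynes is regiochemically reliable, and the 2'-OH emerges free and distinct from the 4'-oxygen, which the chosen plan does not offer.
- Weak points: C3' of A6 carries hydrogen, so the prenyl group would still have to be introduced between two oxygens. That means an O-(1,1-dimethylpropargyl) ether, partial reduction and Claisen rearrangement, about three further steps. Chromium is stoichiometric, A5 is not a routine reagent, and A4 is an electron-poor enynone open to conjugate addition.
- Comparison: the chosen plan carries the complete ring B, prenyl included, into the key step and uses rhodium catalytically.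

**Alternative 3:** Ring B is cut at C1'–C2' and traced to a squarate-derived cyclobutenone. Heating the 4-methoxy-4-alkenylcyclobutenone A7 would open it to a dienylketene, whose 6π electrocyclisation and tautomerisation give the fully substituted phenol A8.
- Merits: the substitution pattern of ring B, prenyl included, follows from the order of additions to the squarate, no transition metal is needed, and the 2'-OH is again free. In regiochemical security this road matches or exceeds the chosen plan.
- Weak points: A7 requires a vinyl-metal reagent that carries a chromone, which is itself an electrophile at C2 and C4. The 4'-oxygen arrives as an isopropyl ether, whose usual selective cleavage beside a methyl ether uses a boron trihalide that the ortho-prenyl phenol would not survive.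
- Comparison: the chosen plan uses one protecting group type removed in a single mild step and simple aromatic fragments, at the price of relying on the silyl group for orientation.

Key step: step 6

Remark: the alkyne insertion in step 6 is assumed to follow the silyl-on-metal orientation established for related annulations of aryl(silyl)alkynes; compounds 1, 3, 5 and 10 are taken as purchasable.

## Route

Step 1
Reactants: 1 2,4-dihydroxybenzaldehyde
Product: 2 2-hydroxy-4-(methoxymethoxy)benzaldehyde
Conditions: MOMCl (1.1 equiv), K2CO3, acetone, 0 °C → rt
Reagents that add atoms: chloromethyl methyl ether, COCCl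
Why: Williamson-type O-alkylation (MOM protection); the 4-OH is the more acidic and more nucleophilic phenol because the 2-OH is held in a hydrogen bond to the aldehyde, so one equivalent of MOMCl with a weak base should mask the 4-OH alone.

Step 2
Reactants: 3 4-methoxyresorcinol
Product: 4 1-methoxy-2,4-bis(methoxymethoxy)benzene
Conditions: NaH (2.4 equiv), MOMCl (2.4 equiv), DMF, 0 °C → rt, N2
Reagents that add atoms: chloromethyl methyl ether, COCCl
Why: Double Williamson etherification through the bis-phenoxide; it is run cold under nitrogen because the electron-rich diphenoxide is sensitive to oxygen.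

Step 3
Reactants: 4 1-methoxy-2,4-bis(methoxymethoxy)benzene; 5 prenyl bromide
Product: 7 1-methoxy-2,4-bis(methoxymethoxy)-3-(3-methylbut-2-enyl)benzene, via aryllithium 6 (not isolated)
Conditions: n-BuLi (1.2 equiv), THF, 0 °C, 1 h; then prenyl bromide (1.3 equiv), −78 °C → rt
Reagents that add atoms: none
Why: Directed ortho-metalation; the C–H bond flanked by two OMOM groups is the most acidic and is doubly chelation-assisted, so 6 should form alone, and SN2 attack of this hindered aryllithium at the primary carbon of the allylic bromide gives the linear prenyl group.

Step 4
Reactants: 7 1-methoxy-2,4-bis(methoxymethoxy)-3-(3-methylbut-2-enyl)benzene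
Product: 9 1-iodo-5-methoxy-2,4-bis(methoxymethoxy)-3-(3-methylbut-2-enyl)benzene, via aryllithium 8 (not isolated)
Conditions: n-BuLi (1.3 equiv), Et2O, 0 °C → rt; then I2 (1.3 equiv) in THF, −78 °C
Reagents that add atoms: iodine, II
Why: Second directed ortho-metalation followed by iodine quench; OMOM is a stronger director than OMe, so the ring position next to the OMOM group is lithiated, and in ether without added amine chelation-directed ring lithiation should outrun deprotonation of the benzylic CH2, whose anion cannot become coplanar with a ring substituted at both ortho positions. Iodine traps 8 at −78 °C much faster than it adds to the trisubstituted alkene.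

Step 5
Reactants: 9 1-iodo-5-methoxy-2,4-bis(methoxymethoxy)-3-(3-methylbut-2-enyl)benzene; 10 ethynyltrimethylsilane
Product: 11 {[5-methoxy-2,4-bis(methoxymethoxy)-3-(3-methylbut-2-enyl)phenyl]ethynyl}trimethylsilane
Conditions: PdCl2(PPh3)2 (3 mol %), CuI (6 mol %), Et3N, THF, 50 °C
Reagents that add atoms: none
Why: Sonogashira coupling of an aryl iodide with a terminal alkyne; the iodide offsets the electron-rich, ortho-substituted ring in oxidative addition to zerovalent palladium, and MOM ethers and the prenyl group are inert to the catalyst pair and the amine.

Step 6
Reactants: 2 2-hydroxy-4-(methoxymethoxy)benzaldehyde; 11 {[5-methoxy-2,4-bis(methoxymethoxy)-3-(3-methylbut-2-enyl)phenyl]ethynyl}trimethylsilane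
Product: 12 3-[5-methoxy-2,4-bis(methoxymethoxy)-3-(3-methylbut-2-enyl)phenyl]-7-(methoxymethoxy)-2-(trimethylsilyl)chromen-4-one
Conditions: [RhCl(cod)]2 (2 mol %), C5H2Ph4 (8 mol %), Cu(OAc)2·H2O (2.2 equiv), o-xylene, 140 °C, N2
Reagents that add atoms: none
Why: This is the rhodium-catalysed oxidative coupling of salicylaldehydes with internal alkynes to 2,3-disubstituted chromones, and the closest known reaction type is that same annulation with diaryl-, dialkyl- and alkyl(aryl)alkynes. [RhCl(cod)]2, C5H2Ph4 and Cu(OAc)2 generate a tetraphenylcyclopentadienyl complex of trivalent rhodium, the phenoxide of 2 binds it, and the aldehyde C–H bond is cleaved to a five-membered acyl rhodacycle. Alkyne 11 inserts into the rhodium–acyl bond to give a seven-membered oxa-rhodacycle, and C–O reductive elimination closes ring C in a formal [4+2] annulation in which O1, C8a, C4a and C4 come from 2 and C3 and C2 from 11; the monovalent rhodium released is reoxidised by two equivalents of divalent copper. No stereocentre is formed. The step needs insertion with the silyl-bearing carbon on rhodium (the future C2) and the aryl-bearing carbon on the acyl carbon (the future C3); the carbanion-stabilising α-silyl effect at the metal-bound carbon and the preference of the bulky Me3Si group for the long Rh–C bond over the forming C–C bond should secure this, as in Larock-type annulations of aryl(silyl)alkynes. It also needs oxidative turnover to outrun decarbonylation of the acyl rhodium and simple hydroacylation, which the chelating phenoxide and the excess of Cu(OAc)2 favour. The trisubstituted prenyl alkene is a poor ligand and a poor insertion partner, and the MOM acetals meet only acetic acid in a non-polar solvent, so both should remain spectators.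

Step 7
Reactants: 12 3-[5-methoxy-2,4-bis(methoxymethoxy)-3-(3-methylbut-2-enyl)phenyl]-7-(methoxymethoxy)-2-(trimethylsilyl)chromen-4-one
Product: 13 3-[5-methoxy-2,4-bis(methoxymethoxy)-3-(3-methylbut-2-enyl)phenyl]-7-(methoxymethoxy)chromen-4-one
Conditions: Bu4NF (1.2 equiv), AcOH (1.2 equiv), THF, 0 °C → rt
Reagents that add atoms: none
Why: Fluoride-induced protodesilylation; fluoride attacks silicon, and the C2–Si bond of this α-oxygenated vinylsilane conjugated to the carbonyl group is cleaved with protonation at C2. Acetic acid buffers the medium so that ring C is not opened by basic fluoride or hydroxide, and MOM ethers and the prenyl group are untouched.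

Step 8
Reactants: 13 3-[5-methoxy-2,4-bis(methoxymethoxy)-3-(3-methylbut-2-enyl)phenyl]-7-(methoxymethoxy)chromen-4-one
Product: 14 piscisoflavone A, 3-[2,4-dihydroxy-5-methoxy-3-(3-methylbut-2-enyl)phenyl]-7-hydroxychromen-4-one
Conditions: 3 M aq HCl, MeOH, 50 °C
Reagents that add atoms: none
Why: Acid-catalysed acetal solvolysis (MOM removal) in methanol, the usual unmasking of prenylated flavonoids; moderate temperature and short reaction time are chosen so that the three acetals exchange before the prenyl alkene is protonated.

## Compound list

1 | 2,4-dihydroxybenzaldehyde | O=Cc1ccc(O)cc1O | starting material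
2 | 2-hydroxy-4-(methoxymethoxy)benzaldehyde | COCOc1ccc(C=O)c(O)c1 | intermediate
3 | 4-methoxyresorcinol (4-methoxybenzene-1,3-diol) | COc1ccc(O)cc1O | starting material
4 | 1-methoxy-2,4-bis(methoxymethoxy)benzene | COCOc1ccc(OC)c(OCOC)c1 | intermediate
5 | prenyl bromide (1-bromo-3-methylbut-2-ene) | CC(C)=CCBr | starting material
6 | [3-methoxy-2,6-bis(methoxymethoxy)phenyl]lithium | [Li]c1c(OCOC)ccc(OC)c1OCOC | intermediate
7 | 1-methoxy-2,4-bis(methoxymethoxy)-3-(3-methylbut-2-enyl)benzene | COCOc1ccc(OC)c(OCOC)c1CC=C(C)C | intermediate
8 | [5-methoxy-2,4-bis(methoxymethoxy)-3-(3-methylbut-2-enyl)phenyl]lithium | [Li]c1cc(OC)c(OCOC)c(CC=C(C)C)c1OCOC | intermediate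
9 | 1-iodo-5-methoxy-2,4-bis(methoxymethoxy)-3-(3-methylbut-2-enyl)benzene | COCOc1c(I)cc(OC)c(OCOC)c1CC=C(C)C | intermediate
10 | ethynyltrimethylsilane | C#C[Si](C)(C)C | starting material
11 | {[5-methoxy-2,4-bis(methoxymethoxy)-3-(3-methylbut-2-enyl)phenyl]ethynyl}trimethylsilane | COCOc1c(C#C[Si](C)(C)C)cc(OC)c(OCOC)c1CC=C(C)C | intermediate
12 | 3-[5-methoxy-2,4-bis(methoxymethoxy)-3-(3-methylbut-2-enyl)phenyl]-7-(methoxymethoxy)-2-(trimethylsilyl)chromen-4-one | COCOc1ccc2c(c1)oc([Si](C)(C)C)c(-c1cc(OC)c(OCOC)c(CC=C(C)C)c1OCOC)c2=O | intermediate
13 | 3-[5-methoxy-2,4-bis(methoxymethoxy)-3-(3-methylbut-2-enyl)phenyl]-7-(methoxymethoxy)chromen-4-one | COCOc1ccc2c(c1)occ(-c1cc(OC)c(OCOC)c(CC=C(C)C)c1OCOC)c2=O | intermediate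
14 | piscisoflavone A, 3-[2,4-dihydroxy-5-methoxy-3-(3-methylbut-2-enyl)phenyl]-7-hydroxychromen-4-one | COc1cc(-c2coc3cc(O)ccc3c2=O)c(O)c(CC=C(C)C)c1O | target

## Step count and least certain steps

Total: 8 steps. Longest linear sequence: 7 steps (3 → 4 → 7 → 9 → 11 → 12 → 13 → 14; steps 2–8). The ring A branch (step 1) joins at step 6.

**Step 6 (key step).**
- Most likely failure: insertion of the alkyne in the reverse sense, with the aryl-bearing carbon on rhodium. The orientation rests on analogy, not on a demonstration with this alkyne class, and an aryl group also stabilises a metal-bound carbon.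
- Further possible failures: loss of the alkynyl silyl group before insertion followed by copper-mediated oxidative dimerisation of the alkyne; decarbonylation of the acyl rhodium at 140 °C; partial acetal cleavage by hot acetic acid; slow insertion of a bulky silylalkyne.
- Fallback (known cross-coupling chemistry, sets out from 9, returns at 13): Miyaura borylation of 9 (B2pin2, PdCl2(dppf), KOAc, dioxane, 80 °C) would give 2-[5-methoxy-2,4-bis(methoxymethoxy)-3-(3-methylbut-2-enyl)phenyl]-4,4,5,5-tetramethyl-1,3,2-dioxaborolane F1. Separately, purchased 2,4-dihydroxyacetophenone F2 would be converted with MOMCl and K2CO3 into 1-[2-hydroxy-4-(methoxymethoxy)phenyl]ethanone F3, condensed with DMF dimethyl acetal to (E)-3-(dimethylamino)-1-[2-hydroxy-4-(methoxymethoxy)phenyl]prop-2-en-1-one F4, and cyclised with I2 to 3-iodo-7-(methoxymethoxy)chromen-4-one F5. Suzuki–Miyaura coupling of F1 with F5 (PdCl2(dppf), K2CO3, dioxane/H2O, 80 °C) would give 13 directly, and the route resumes at step 8.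

**Step 4.**
- Most likely failure: deprotonation at the benzylic, allylic CH2 of the prenyl group, or lithiation next to OMe, in place of lithiation next to OMOM. The CH2 lies between two coordinating OMOM groups.
- Fallback (sets out from 4, returns at 11): the order is reversed so that no organolithium meets the prenyl group before it is installed. Electrophilic iodination of 4 with N-iodosuccinimide in MeCN, at the position ortho and para to the two OMOM groups, would give 1-iodo-5-methoxy-2,4-bis(methoxymethoxy)benzene F6. Sonogashira coupling with 10 would give {[5-methoxy-2,4-bis(methoxymethoxy)phenyl]ethynyl}trimethylsilane F7. Lithiation between the two OMOM groups (n-BuLi, THF, −78 → 0 °C) would give [3-methoxy-2,6-bis(methoxymethoxy)-5-(trimethylsilylethynyl)phenyl]lithium F8, and alkylation with 5 would give 11.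

**Step 7.**
- Most likely failure: sluggish C–Si cleavage under buffered fluoride, or opening of ring C by attack of fluoride or adventitious hydroxide at C2 if the buffer is omitted to speed the reaction.
- Fallback (sets out from 12, returns at 14): the fluoride step is dropped and 12 is treated directly with HCl in MeOH at 50 °C. Protonation of the chromone carbonyl gives a 4-hydroxybenzopyrylium ion whose C2–Si bond is cleaved by the solvent while the MOM ethers are solvolysed in the same operation. This path makes no new compound (F0).

**Step 8.**
- Most likely failure: acid-catalysed addition of the freed 2'- or 4'-phenol to the protonated prenyl alkene (chroman ring closure), or hydration of the alkene, on prolonged exposure to HCl.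
- Fallback (sets out from 13, returns at 14): a silyl-transfer deprotection without protic acid. TMSOTf and 2,2'-bipyridyl in MeCN at 0 °C would convert the three aryl MOM ethers into 3-[5-methoxy-3-(3-methylbut-2-enyl)-2,4-bis(trimethylsilyloxy)phenyl]-7-(trimethylsilyloxy)chromen-4-one F9, and addition of water would hydrolyse the silyl ethers to 14 under near-neutral conditions.

## Further compounds

F1 | step 6 | 2-[5-methoxy-2,4-bis(methoxymethoxy)-3-(3-methylbut-2-enyl)phenyl]-4,4,5,5-tetramethyl-1,3,2-dioxaborolane | COCOc1c(B2OC(C)(C)C(C)(C)O2)cc(OC)c(OCOC)c1CC=C(C)C
F2 | step 6 | 2,4-dihydroxyacetophenone (purchased) | CC(=O)c1ccc(O)cc1O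
F3 | step 6 | 1-[2-hydroxy-4-(methoxymethoxy)phenyl]ethanone | COCOc1ccc(C(C)=O)c(O)c1
F4 | step 6 | (E)-3-(dimethylamino)-1-[2-hydroxy-4-(methoxymethoxy)phenyl]prop-2-en-1-one | COCOc1ccc(C(=O)/C=C/N(C)C)c(O)c1
F5 | step 6 | 3-iodo-7-(methoxymethoxy)chromen-4-one | COCOc1ccc2c(c1)occ(I)c2=O
F6 | step 4 | 1-iodo-5-methoxy-2,4-bis(methoxymethoxy)benzene | COCOc1cc(OCOC)c(OC)cc1I
F7 | step 4 | {[5-methoxy-2,4-bis(methoxymethoxy)phenyl]ethynyl}trimethylsilane | COCOc1cc(OCOC)c(OC)cc1C#C[Si](C)(C)C
F8 | step 4 | [3-methoxy-2,6-bis(methoxymethoxy)-5-(trimethylsilylethynyl)phenyl]lithium | COCOc1c([Li])c(OCOC)c(OC)cc1C#C[Si](C)(C)C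
F0 | step 7 | none | none
F9 | step 8 | 3-[5-methoxy-3-(3-methylbut-2-enyl)-2,4-bis(trimethylsilyloxy)phenyl]-7-(trimethylsilyloxy)chromen-4-one | COc1cc(-c2coc3cc(O[Si](C)(C)C)ccc3c2=O)c(O[Si](C)(C)C)c(CC=C(C)C)c1O[Si](C)(C)C
A1 | alternative 1 | 2-iodo-5-(methoxymethoxy)phenyl acetate | CC(=O)Oc1cc(OCOC)ccc1I
A2 | alternative 1 | {[5-methoxy-2,4-bis(methoxymethoxy)-3-(3-methylbut-2-enyl)phenyl]methyl}zinc chloride | COCOc1c(C[Zn]Cl)cc(OC)c(OCOC)c1CC=C(C)C
A3 | alternative 1 | 2-{2-[5-methoxy-2,4-bis(methoxymethoxy)-3-(3-methylbut-2-enyl)phenyl]acetyl}-5-(methoxymethoxy)phenyl acetate | CC(=O)Oc1cc(OCOC)ccc1C(=O)Cc1cc(OC)c(OCOC)c(CC=C(C)C)c1OCOC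
A4 | alternative 2 | 3-ethynyl-7-(methoxymethoxy)chromen-4-one | COCOc1ccc2c(c1)occ(C#C)c2=O
A5 | alternative 2 | pentacarbonyl{methoxy[1-(methoxymethoxy)ethenyl]methylidene}chromium, (CO)5Cr=C(OMe)C(OCH2OMe)=CH2 | COCOC(=C)C(OC)=[Cr](=C=O)(=C=O)(=C=O)(=C=O)=C=O
A6 | alternative 2 | 3-[2-hydroxy-5-methoxy-4-(methoxymethoxy)phenyl]-7-(methoxymethoxy)chromen-4-one | COCOc1ccc2c(c1)occ(-c1cc(OC)c(OCOC)cc1O)c2=O
A7 | alternative 3 | 4-methoxy-4-{(E)-2-[7-(methoxymethoxy)-4-oxochromen-3-yl]ethenyl}-2-(3-methylbut-2-enyl)-3-(propan-2-yloxy)cyclobut-2-en-1-one (racemic) | COCOc1ccc2c(c1)occ(/C=C/C1(OC)C(OC(C)C)=C(CC=C(C)C)C1=O)c2=O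
A8 | alternative 3 | 3-[2-hydroxy-5-methoxy-3-(3-methylbut-2-enyl)-4-(propan-2-yloxy)phenyl]-7-(methoxymethoxy)chromen-4-one | COCOc1ccc2c(c1)occ(-c1cc(OC)c(OC(C)C)c(CC=C(C)C)c1O)c2=O
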